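The runs are calculated for an exercise; noise was put on by code.

With the constants hidden, the runs themselves must supply a clock for the catalyst.

the same everywhere: free catalyst 2 mol%
- cedar: solid substrate 0.12 M; reagent 1 equiv; run made earlier
- larch: solid substrate 0.50 M; reagent 1 equiv; run made earlier
- flask: solid substrate 0.25 M; reagent 1.00 equiv; time 3.0 min

| run | time / min | target / % | solid substrate / % |
|---|---|---|---|
| cedar | 0.833 | 6.7 | 67.6 |
| cedar | 1.50 | 11.0 | 55.3 |
| cedar | 2.50 | 14.5 | 35.1 |
| cedar | 3.00 | 16.1 | 25.4 |
| larch | 0.833 | 4.9 | 89.2 |
| larch | 1.50 | 9.2 | 81.6 |
| larch | 2.50 | 12.9 | 69.8 |
| larch | 3.00 | 14.7 | 64.4 |

(readings scatter by 0.5 percentage points)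

- percent here means solid substrate units held: one side product counts as two
- solid substrate is a solid; its amount is given per volume of the solution
- candidate steps: catalyst intermediate B <-> catalyst intermediate C; starting material + target -> side product; solid substrate <-> starting material; catalyst intermediate C -> free catalyst + target; starting material + free catalyst -> catalyst intermediate A; reagent + catalyst intermediate A -> catalyst intermediate B
- at the start none of the solid substrate is in solution

- green: doubling the amount of free catalyst, all else as stated
- teal: doubling the amount of reagent, all else as stated
- ochre: doubling the solubility of the solid substrate, all else as stated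
- blue: doubling the dissolution coefficient of the solid substrate, all else as stated

- target at 3.0 min, in percent of the solid substrate charged
- the change that raises the amount of target at 3.0 min, in percent of the solid substrate charged most ("none" if none brings more than 2 percentage points) (green / teal / ochre / blue / none)
- amount of target at 3.0 min, in percent of the solid substrate charged, after teal

Two chemists dispute the flask. The first says the catalyst keeps the time, and she reads from each run at 3.00 min the time multiplied by the loading and divided by the target percent: 0.373 min in cedar and 0.408 min in larch. Their mean is the net turnover time, the minutes one catalyst spends per target left standing (its inverse is a net turnover frequency), 0.390 min. The flask's 3.0 min then holds 7.68 turnovers, which at 2 mol% gives 15.4 % of target, and doubled catalyst gives 30.7 %. Larch, with more reagent per volume than cedar but also more solid substrate and free catalyst, has the longer turnover time, so she expects little from teal.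

The second chemist points to the solid, 64.4 % of it still present in larch, and holds that the target per volume follows its crawl into solution. Cedar's 19.3 mM of target would then mean 7.73 % in the flask, and he names ochre or blue as the change to make. But larch holds 73.5 mM, more than cedar by a factor of 3.80 against a factor of 4.17 in charge, so I side with her.

The forecast, reasoning that “target in M scales with catalyst”, says 15.5 %, green and 16.5 % after teal.

The flask gives 15.7 %. The best change is green, gaining 12 percentage points, against 2 points for ochre, 1 point for blue and 0.23 points for teal, which reaches 16.0 %.

    catalyst intermediate B ⇌ catalyst intermediate C (K = 2.60, k = 2.70 s⁻¹)
    starting material + target → side product (k = 0.390 M⁻¹ s⁻¹)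
    solid substrate ⇌ starting material, rate k3*(cs3 - [starting material]) while solid is left; crystals form when [starting material] > cs3 (solubility = 34.0 mM, k = 0.0580 s⁻¹)
    catalyst intermediate C → free catalyst + target (k = 7.20 s⁻¹)
    starting material + free catalyst → catalyst intermediate A (k = 4.30 M⁻¹ s⁻¹)
    reagent + catalyst intermediate A → catalyst intermediate B (k = 16.0 M⁻¹ s⁻¹)

At 1.41 min this flask makes target faster than it uses it up, by a factor of 2.05, and up to 3.0 min a net 30.3 % of the solid substrate charged passes from catalyst intermediate B to catalyst intermediate C while a net 14.5 % goes through the step from starting material and target to side product, and the net turnover time counts that difference. The second chemist's attention to supply has its region late in this flask: at 30.0 min solid substrate and starting material stand at 0 % and 0 %, and target at 19.4 %, less than the clock's 154 %.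

A neighbour flask with 0.8 mol% of free catalyst, read at the same time, should by the same 7.68 turnovers hold 6.14 %; it gives 6.72 %.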